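**Retrosynthetic overview**

- Chiricanine C (25) ⇒ resorcinol monopivalate 18: the C5 pivalate is cleaved last, the C3 hydroxyl is methylated, and the C4 prenyl group comes from a Claisen shift of the C3 O-(1,1-dimethylallyl) ether.
- 18 ⇒ open-chain enyne pivalate 14 + CO: a rhodium-catalysed [5+1] benzannulation forms C3–C4 and C2–C3 and closes ring A. Ring A is the only ring built in the route; the phenyl ring arrives with boronic acid 7.
- 14 ⇒ enal 10 + ethynylmagnesium bromide + pivaloyl chloride; 10 ⇒ (Z)-iodoenoate 6 + (E)-styrylboronic acid (Suzuki–Miyaura); 6 ⇒ 4-methylpent-3-enal + an α-iodo ylide (Wittig).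
- Feature: ring A (C1 styryl, C2 prenyl, C3 OMe, C4 prenyl, C5 OH, C6 H) is a pentasubstituted benzene whose two meta oxygens at C3 and C5 must be told apart and whose C1 and C2 carbon substituents are adjacent. The benzannulation delivers C3 as a free hydroxyl (from CO) beside a C5 ester and takes C1 and C2 from the trisubstituted alkene of 14.

Key step: step 7

Assumption: carbonate 19 is treated as a purchasable reagent, and the carbinol centre of 13 and 14 is carried as a racemate because it becomes the sp2 ring carbon C6 in step 7.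

**Route**

Step 1
Reactants: 1 4-methylpent-3-en-1-ol
Product: 2 4-methylpent-3-enal
Conditions: Dess–Martin periodinane, NaHCO3, CH2Cl2, 0 °C to rt; dried solution used at once
Reagents that add atoms: none
Why: Dess–Martin oxidation takes a primary homoallylic alcohol to the aldehyde without over-oxidation, and the bicarbonate buffer with immediate use of the solution should keep the β,γ-alkene from moving into conjugation.

Step 2
Reactants: 2 4-methylpent-3-enal; 3 ethyl 2-(triphenyl-λ5-phosphanylidene)acetate; 4 N-iodosuccinimide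
Product: 6 ethyl (2Z)-2-iodo-6-methylhepta-2,5-dienoate, via iodo ylide 5 (not isolated)
Conditions: 3, NIS, CH2Cl2, −20 °C; then 2, −20 °C to rt
Reagents that add atoms: ethyl 2-(triphenyl-λ5-phosphanylidene)acetate 3, CCOC(=O)C=P(c1ccccc1)(c1ccccc1)c1ccccc1; N-iodosuccinimide 4, O=C1CCC(=O)N1I
Why: Wittig olefination with the α-iodo stabilised ylide 5, formed by iodination of 3 with NIS and deprotonation by the succinimide anion, places the ester trans to the aldehyde residue as stabilised ylides do, which fixes the (2Z)-iodoenoate geometry that later puts the prenyl group trans to the carbinol carbon.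

Step 3
Reactants: 6 ethyl (2Z)-2-iodo-6-methylhepta-2,5-dienoate; 7 (E)-2-phenylethenylboronic acid
Product: 8 ethyl (2E)-6-methyl-2-[(E)-2-phenylethenyl]hepta-2,5-dienoate
Conditions: PdCl2(dppf) (5 mol%), K3PO4, THF/H2O, 40 °C
Reagents that add atoms: (E)-2-phenylethenylboronic acid 7, OB(O)/C=C/c1ccccc1
Why: Suzuki–Miyaura coupling of an alkenyl iodide with an alkenylboronic acid proceeds with retention at both alkenes, so the styryl group replaces iodine cis to the CH2 of the prenyl arm, and the mild phosphate base at 40 °C should leave the skipped diene and the ester in place.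

Step 4
Reactants: 8 ethyl (2E)-6-methyl-2-[(E)-2-phenylethenyl]hepta-2,5-dienoate
Product: 9 (2E)-6-methyl-2-[(E)-2-phenylethenyl]hepta-2,5-dien-1-ol
Conditions: i-Bu2AlH (2.2 equiv), CH2Cl2, −78 °C; aq. potassium sodium tartrate
Reagents that add atoms: none
Why: i-Bu2AlH effects clean 1,2-reduction of the α,β-unsaturated ester to the allylic alcohol at low temperature without touching the alkenes or their geometry.

Step 5
Reactants: 9 (2E)-6-methyl-2-[(E)-2-phenylethenyl]hepta-2,5-dien-1-ol
Product: 10 (2E)-6-methyl-2-[(E)-2-phenylethenyl]hepta-2,5-dienal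
Conditions: MnO2 (excess), CH2Cl2, rt
Reagents that add atoms: none
Why: MnO2 oxidises the allylic alcohol selectively to the enal under neutral conditions, the alkene already having the thermodynamically preferred geometry with the β-substituent trans to the formyl group.

Step 6
Reactants: 10 (2E)-6-methyl-2-[(E)-2-phenylethenyl]hepta-2,5-dienal; 11 ethynylmagnesium bromide; 12 pivaloyl chloride
Product: 14 (4E)-8-methyl-4-[(E)-2-phenylethenyl]nona-4,7-dien-1-yn-3-yl pivalate (racemic), via bromomagnesium alkoxide 13 (not isolated)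
Conditions: HC≡CMgBr, THF, −78 to 0 °C; then PivCl, DMAP (cat.), 0 °C to rt
Reagents that add atoms: ethynylmagnesium bromide 11, C#C[Mg]Br; pivaloyl chloride 12, CC(C)(C)C(=O)Cl
Why: Grignard 1,2-addition of the acetylide to the enal followed by O-acylation of the magnesium alkoxide 13 in the same flask gives the propargylic pivalate; the new carbinol centre forms without control as a racemate, which is of no consequence because it becomes the sp2 carbon C6 of ring A in step 7.

Step 7
Reactants: 14 (4E)-8-methyl-4-[(E)-2-phenylethenyl]nona-4,7-dien-1-yn-3-yl pivalate; 15 carbon monoxide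
Product: 18 3-hydroxy-4-(3-methylbut-2-en-1-yl)-5-[(E)-2-phenylethenyl]phenyl pivalate, via dienylketene 16 (not isolated), via cyclohexadienone 17 (not isolated)
Conditions: [RhCl(CO)2]2 (5 mol%), CO (50–80 atm, autoclave), CH2Cl2, 80 °C
Reagents that add atoms: carbon monoxide 15, [C-]#[O+]
Why: Monovalent rhodium activates the terminal alkyne of 14, the pivalate carbonyl oxygen adds to the internal alkyne carbon, and opening of the resulting dioxolenium ion at the propargylic C–O bond (1,2-acyloxy shift) leaves a rhodium dienylcarbene at the former alkyne terminus, which inserts CO (forming C3–C4) and releases dienylketene 16. Ring A closes by thermal 6π-electrocyclisation of 16, in which the ketene carbon C3 bonds to the prenyl-bearing alkene carbon C2, and dienone 17 tautomerises to the phenol. The closest known reaction type is this same rhodium-catalysed [5+1] carbonylative benzannulation of 3-acyloxy-1,4-enynes to resorcinol monoesters, applied here to a substrate that carries an extra styryl group on the alkene. No stereocentre is created, and the racemic carbinol centre of 14 is erased as it becomes aromatic C6. The step needs 1,2- over 1,3-acyloxy migration, which the unsubstituted alkyne terminus secures, and CO capture ahead of five-membered ring closure of the carbene, which the CO pressure secures. It also needs a triene that can reach the closing geometry, which the alkene geometry set in steps 2 and 3 secures by placing the prenyl group trans to the carbinol carbon so that only hydrogen points into the forming ring; the outcome is a free C3 hydroxyl beside a C5 pivalate, with styryl at C1 and prenyl at C2.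

Step 8
Reactants: 18 3-hydroxy-4-(3-methylbut-2-en-1-yl)-5-[(E)-2-phenylethenyl]phenyl pivalate; 19 tert-butyl 2-methylbut-3-en-2-yl carbonate
Product: 20 3-[(2-methylbut-3-en-2-yl)oxy]-4-(3-methylbut-2-en-1-yl)-5-[(E)-2-phenylethenyl]phenyl pivalate
Conditions: Pd(PPh3)4 (5 mol%), THF, 0 °C
Reagents that add atoms: tert-butyl 2-methylbut-3-en-2-yl carbonate 19, C=CC(C)(C)OC(=O)OC(C)(C)C
Why: Tsuji–Trost allylic etherification: zerovalent palladium ionises carbonate 19 with loss of CO2, the tert-butoxide released deprotonates the phenol, and the phenoxide attacks the more substituted terminus of the 1,1-dimethylallyl palladium complex under kinetic control at 0 °C to give the tertiary ether, the aryl pivalate being inert.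

Step 9
Reactants: 20 3-[(2-methylbut-3-en-2-yl)oxy]-4-(3-methylbut-2-en-1-yl)-5-[(E)-2-phenylethenyl]phenyl pivalate
Product: 22 3-hydroxy-2,4-bis(3-methylbut-2-en-1-yl)-5-[(E)-2-phenylethenyl]phenyl pivalate, via ortho-dienone 21 (not isolated)
Conditions: PhNEt2, 130 °C, sealed tube
Reagents that add atoms: none
Why: Aromatic Claisen rearrangement ([3,3] sigmatropic shift) carries the allyl terminus to C4, the only ortho carbon that bears hydrogen, where tautomerisation of dienone 21 makes the shift irreversible, while migration to the blocked C2 can only revert, and the basic amine solvent suppresses acid-promoted chroman formation.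

Step 10
Reactants: 22 3-hydroxy-2,4-bis(3-methylbut-2-en-1-yl)-5-[(E)-2-phenylethenyl]phenyl pivalate; 23 iodomethane
Product: 24 3-methoxy-2,4-bis(3-methylbut-2-en-1-yl)-5-[(E)-2-phenylethenyl]phenyl pivalate
Conditions: MeI, K2CO3, DMF, rt
Reagents that add atoms: iodomethane 23, CI
Why: Williamson ether synthesis: the hindered but acidic C3 phenol is O-methylated by MeI under K2CO3 in DMF, conditions under which the bulky aryl pivalate should not be cleaved.

Step 11
Reactants: 24 3-methoxy-2,4-bis(3-methylbut-2-en-1-yl)-5-[(E)-2-phenylethenyl]phenyl pivalate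
Product: 25 chiricanine C, 3-methoxy-2,4-bis(3-methylbut-2-en-1-yl)-5-[(E)-2-phenylethenyl]phenol
Conditions: NaOMe, MeOH, rt; then aq. NH4Cl
Reagents that add atoms: none
Why: Base-mediated transesterification (methanolysis) removes the aryl pivalate because phenoxide is a good leaving group, and the methyl ether, the prenyl groups and the (E)-styryl alkene are inert to methoxide.

**Compound list**

1 | 4-methylpent-3-en-1-ol | CC(C)=CCCO | starting material
2 | 4-methylpent-3-enal | CC(C)=CCC=O | intermediate
3 | ethyl 2-(triphenyl-λ5-phosphanylidene)acetate | CCOC(=O)C=P(c1ccccc1)(c1ccccc1)c1ccccc1 | starting material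
4 | N-iodosuccinimide | O=C1CCC(=O)N1I | starting material
5 | ethyl 2-iodo-2-(triphenyl-λ5-phosphanylidene)acetate (iodo ylide, not isolated) | CCOC(=O)C(I)=P(c1ccccc1)(c1ccccc1)c1ccccc1 | intermediate
6 | ethyl (2Z)-2-iodo-6-methylhepta-2,5-dienoate | CCOC(=O)/C(I)=C/CC=C(C)C | intermediate
7 | (E)-2-phenylethenylboronic acid | OB(O)/C=C/c1ccccc1 | starting material
8 | ethyl (2E)-6-methyl-2-[(E)-2-phenylethenyl]hepta-2,5-dienoate | CCOC(=O)/C(/C=C/c1ccccc1)=C/CC=C(C)C | intermediate
9 | (2E)-6-methyl-2-[(E)-2-phenylethenyl]hepta-2,5-dien-1-ol | OC/C(/C=C/c1ccccc1)=C/CC=C(C)C | intermediate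
10 | (2E)-6-methyl-2-[(E)-2-phenylethenyl]hepta-2,5-dienal | O=C/C(/C=C/c1ccccc1)=C/CC=C(C)C | intermediate
11 | ethynylmagnesium bromide | C#C[Mg]Br | starting material
12 | pivaloyl chloride | CC(C)(C)C(=O)Cl | starting material
13 | bromomagnesium (4E)-8-methyl-4-[(E)-2-phenylethenyl]nona-4,7-dien-1-yn-3-olate (racemic, not isolated) | C#CC(O[Mg]Br)/C(/C=C/c1ccccc1)=C/CC=C(C)C | intermediate
14 | (4E)-8-methyl-4-[(E)-2-phenylethenyl]nona-4,7-dien-1-yn-3-yl pivalate (racemic) | C#CC(OC(=O)C(C)(C)C)/C(/C=C/c1ccccc1)=C/CC=C(C)C | intermediate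
15 | carbon monoxide | [C-]#[O+] | starting material
16 | (3E,5E)-9-methyl-1-oxo-5-[(E)-2-phenylethenyl]deca-1,3,5,8-tetraen-3-yl pivalate (dienylketene, not isolated) | O=C=C/C(OC(=O)C(C)(C)C)=C\C(\C=C\c1ccccc1)=C\CC=C(C)C | intermediate
17 | 4-(3-methylbut-2-en-1-yl)-3-oxo-5-[(E)-2-phenylethenyl]cyclohexa-1,5-dien-1-yl pivalate (racemic, not isolated) | O=C1C=C(OC(=O)C(C)(C)C)C=C(/C=C/c2ccccc2)C1CC=C(C)C | intermediate
18 | 3-hydroxy-4-(3-methylbut-2-en-1-yl)-5-[(E)-2-phenylethenyl]phenyl pivalate | Oc1cc(OC(=O)C(C)(C)C)cc(/C=C/c2ccccc2)c1CC=C(C)C | intermediate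
19 | tert-butyl 2-methylbut-3-en-2-yl carbonate | C=CC(C)(C)OC(=O)OC(C)(C)C | starting material
20 | 3-[(2-methylbut-3-en-2-yl)oxy]-4-(3-methylbut-2-en-1-yl)-5-[(E)-2-phenylethenyl]phenyl pivalate | C=CC(C)(C)Oc1cc(OC(=O)C(C)(C)C)cc(/C=C/c2ccccc2)c1CC=C(C)C | intermediate
21 | 4,6-bis(3-methylbut-2-en-1-yl)-5-oxo-3-[(E)-2-phenylethenyl]cyclohexa-1,3-dien-1-yl pivalate (racemic, not isolated) | O=C1C(CC=C(C)C)C(OC(=O)C(C)(C)C)=CC(/C=C/c2ccccc2)=C1CC=C(C)C | intermediate
22 | 3-hydroxy-2,4-bis(3-methylbut-2-en-1-yl)-5-[(E)-2-phenylethenyl]phenyl pivalate | Oc1c(CC=C(C)C)c(OC(=O)C(C)(C)C)cc(/C=C/c2ccccc2)c1CC=C(C)C | intermediate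
23 | iodomethane | CI | starting material
24 | 3-methoxy-2,4-bis(3-methylbut-2-en-1-yl)-5-[(E)-2-phenylethenyl]phenyl pivalate | COc1c(CC=C(C)C)c(OC(=O)C(C)(C)C)cc(/C=C/c2ccccc2)c1CC=C(C)C | intermediate
25 | chiricanine C, 3-methoxy-2,4-bis(3-methylbut-2-en-1-yl)-5-[(E)-2-phenylethenyl]phenol | COc1c(CC=C(C)C)c(O)cc(/C=C/c2ccccc2)c1CC=C(C)C | target

**Totals**

Total step count: 11. Longest linear sequence: 11 steps (1 to 25); all other partners are purchased.

**Steps most likely to fail**

Step 7. After the acyloxy shift the rhodium carbene may close to a five-membered ring onto the neighbouring alkene or the styryl group before CO is taken up. A competing 1,3-acyloxy shift may divert material to allene-derived [4+1] products. The conjugated styryl diene may also bind monovalent rhodium and stall turnover. The fallback takes the styryl group out of the ring-forming step and installs it on the finished arene by cross-coupling; it sets out from 6 (and uses 7) and comes back at 18. Reduction of 6 with i-Bu2AlH should give (2Z)-2-iodo-6-methylhepta-2,5-dien-1-ol F1, and MnO2 the aldehyde (2Z)-2-iodo-6-methylhepta-2,5-dienal F2. Ethynylmagnesium bromide followed by pivaloyl chloride in one flask, by way of bromomagnesium (4Z)-4-iodo-8-methylnona-4,7-dien-1-yn-3-olate F3, should give (4Z)-4-iodo-8-methylnona-4,7-dien-1-yn-3-yl pivalate F4. The same [RhCl(CO)2]2/CO benzannulation, now on a substrate without a conjugated diene, should pass through (3E,5Z)-5-iodo-9-methyl-1-oxodeca-1,3,5,8-tetraen-3-yl pivalate F5 and 5-iodo-4-(3-methylbut-2-en-1-yl)-3-oxocyclohexa-1,5-dien-1-yl pivalate F6 to 3-hydroxy-5-iodo-4-(3-methylbut-2-en-1-yl)phenyl pivalate F7. Suzuki–Miyaura coupling of F7 with 7 (PdCl2(dppf), K3PO4, THF/H2O) then returns 18. This fallback still depends on the rhodium benzannulation and on the alkenyl C–I bond surviving the carbonyl-saturated rhodium centre.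

Step 8. Zerovalent palladium may re-ionise the tertiary allyl ether and let it drift to the linear O-prenyl ether or to C-allylated material, and the ortho-prenylated phenol may react slowly. The fallback sets out from 18 and comes back at 20. Copper-catalysed propargylic etherification of 18 with 3-chloro-3-methylbut-1-yne (CuCl2 cat., DBU, MeCN, 0 °C) should give 3-[(2-methylbut-3-yn-2-yl)oxy]-4-(3-methylbut-2-en-1-yl)-5-[(E)-2-phenylethenyl]phenyl pivalate F8. Semihydrogenation of its terminal alkyne (H2, Pd/CaCO3 poisoned with Pb(OAc)2, quinoline, EtOAc, rt) then gives 20.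

Step 9. On heating, the tertiary ether may fragment to 18 and isoprene, the allyl group may shift to the blocked C2 and travel on to C6, or the ortho-prenylphenol formed may close to a chroman. The fallback replaces the sigmatropic shift of the tertiary ether with a cationic 1,3-shift of the primary ether; it sets out from 18 and comes back at 22, bypassing steps 8 and 9. O-Alkylation of 18 with prenyl bromide (K2CO3, acetone) should give 3-[(3-methylbut-2-en-1-yl)oxy]-4-(3-methylbut-2-en-1-yl)-5-[(E)-2-phenylethenyl]phenyl pivalate F9. Montmorillonite K10 clay in CH2Cl2 at 0 °C should then move the prenyl group from oxygen to the adjacent free ortho carbon C4 to give 22.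

**Further compounds**

F1 | step 7 | (2Z)-2-iodo-6-methylhepta-2,5-dien-1-ol | OC/C(I)=C/CC=C(C)C
F2 | step 7 | (2Z)-2-iodo-6-methylhepta-2,5-dienal | O=C/C(I)=C/CC=C(C)C
F3 | step 7 | bromomagnesium (4Z)-4-iodo-8-methylnona-4,7-dien-1-yn-3-olate | C#CC(O[Mg]Br)/C(I)=C/CC=C(C)C
F4 | step 7 | (4Z)-4-iodo-8-methylnona-4,7-dien-1-yn-3-yl pivalate | C#CC(OC(=O)C(C)(C)C)/C(I)=C/CC=C(C)C
F5 | step 7 | (3E,5Z)-5-iodo-9-methyl-1-oxodeca-1,3,5,8-tetraen-3-yl pivalate | O=C=C/C(OC(=O)C(C)(C)C)=C\C(I)=C\CC=C(C)C
F6 | step 7 | 5-iodo-4-(3-methylbut-2-en-1-yl)-3-oxocyclohexa-1,5-dien-1-yl pivalate | O=C1C=C(OC(=O)C(C)(C)C)C=C(I)C1CC=C(C)C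
F7 | step 7 | 3-hydroxy-5-iodo-4-(3-methylbut-2-en-1-yl)phenyl pivalate | Oc1cc(OC(=O)C(C)(C)C)cc(I)c1CC=C(C)C
F8 | step 8 | 3-[(2-methylbut-3-yn-2-yl)oxy]-4-(3-methylbut-2-en-1-yl)-5-[(E)-2-phenylethenyl]phenyl pivalate | C#CC(C)(C)Oc1cc(OC(=O)C(C)(C)C)cc(/C=C/c2ccccc2)c1CC=C(C)C
F9 | step 9 | 3-[(3-methylbut-2-en-1-yl)oxy]-4-(3-methylbut-2-en-1-yl)-5-[(E)-2-phenylethenyl]phenyl pivalate | CC(C)=CCOc1cc(OC(=O)C(C)(C)C)cc(/C=C/c2ccccc2)c1CC=C(C)C
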